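**Plan**
1. Retrosynthesis: the phenol is released last; the seven-membered ring is cut at C8–C9 (alkenyl bromide plus aldehyde); then C4–isopropyl, C5–C6 (aldol) and C1–C10 (conjugate addition) are cut, leading back to 3-methylcyclopent-2-en-1-one.
2. Feature used: ring atoms C9 (carbinol) and C8 (bearing the exocyclic methylidene) form a 2-methylidenecycloheptan-1-ol unit, the signature of an alkenylchromium addition to an aldehyde.
3. Forward: the cyclopentane is present from the start; C1 is made quaternary, the C6–C8 arm is joined by an aldol reaction, isopropyl is added at C4, the C6 hydroxyl is acylated, the C1 vinyl group becomes CH2CHO, and the seven-membered ring is closed last.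
4. Stereochemistry: C1 is set by a chiral copper–NHC catalyst; C5 and C6 (one aldol event), C4 (addition anti to the C5 arm) and C9 (ring closure) are relayed from C1 by substrate control.
5. Helpers: a trimethylsilyl group on the C1 vinyl carbon makes that substituent bulky for the aldol and is removed in step 4; the phenol is carried as its acetate and freed in step 9.

Key step: step 8

Remark: locants follow the daucane skeleton (C1 quaternary methyl carbon; C2, C3 ring CH2; C4 isopropyl carbinol; C5 ring-fusion CH; C6 ester carbinol; C7 CH2; C8 methylidene carbon; C9 free carbinol; C10 CH2). It is assumed that the ligand enantiomer giving the 3S adduct in step 1 is used, both enantiomers being accessible.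

Step 1
Reactants: 1 3-methylcyclopent-2-en-1-one; 2 ethynyl(trimethyl)silane
Product: 5 trimethyl({(3S)-3-methyl-3-[1-(trimethylsilyl)ethenyl]cyclopent-1-en-1-yl}oxy)silane, via alkenylalane 3 (not isolated), via aluminium enolate 4 (not isolated)
Conditions: 2, i-Bu2AlH, hexanes/THF, 55 °C; then 1, Cu(OTf)2 (5 mol %), chiral sulfonate-bearing imidazolinium salt (NHC precursor, premetalated with Ag2O, 2.5 mol %), THF, 22 °C; then TMSOTf, −78 to 0 °C
Reagents that add atoms: trimethylsilyl trifluoromethanesulfonate, C[Si](C)(C)OS(=O)(=O)C(F)(F)F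
Why: Hydroalumination of the silylalkyne places aluminium on the silicon-bearing carbon, the copper-catalysed asymmetric conjugate addition of this alkenylalane to the β-methyl enone (a known route to quaternary β-carbons of cyclopentanones) sets C1 under control of the chiral NHC ligand, and O-silylation of the aluminium enolate fixes the enolate regiochemistry between C4 and C5.

Step 2
Reactants: 6 3-bromobut-3-en-1-ol
Product: 7 3-bromobut-3-enal
Conditions: Dess–Martin periodinane, NaHCO3, CH2Cl2, 0 °C; cold filtration through a short silica pad, solution used at once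
Reagents that add atoms: none
Why: Dess–Martin oxidation of a primary homoallylic alcohol under buffered, non-basic conditions should give the β,γ-unsaturated aldehyde without migration of the double bond into conjugation.

Step 3
Reactants: 5 trimethyl({(3S)-3-methyl-3-[1-(trimethylsilyl)ethenyl]cyclopent-1-en-1-yl}oxy)silane; 7 3-bromobut-3-enal
Product: 11 (2S,3S)-2-[(1S)-3-bromo-1-hydroxybut-3-en-1-yl]-3-methyl-3-[1-(trimethylsilyl)ethenyl]cyclopentan-1-one, via lithium enolate 8 (not isolated), via boron enolate 9 (not isolated), via boron aldolate 10 (not isolated)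
Conditions: MeLi, THF, 0 °C; n-Bu2BOTf, −78 °C; 7, −78 °C; then H2O2, pH 7 phosphate buffer, MeOH, 0 °C
Reagents that add atoms: none
Why: Methyllithium cleavage of the silyl enol ether, lithium-to-boron exchange and a boron aldol reaction through a closed Zimmerman–Traxler chair should give the anti aldol from the ring-locked E enolate, with the aldehyde approaching C5 on the face opposite the bulky 1-(trimethylsilyl)ethenyl group at C1, so that C5 (S) and C6 (S) are set together.

Step 4
Reactants: 11 (2S,3S)-2-[(1S)-3-bromo-1-hydroxybut-3-en-1-yl]-3-methyl-3-[1-(trimethylsilyl)ethenyl]cyclopentan-1-one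
Product: 12 (2S,3R)-2-[(1S)-3-bromo-1-hydroxybut-3-en-1-yl]-3-ethenyl-3-methylcyclopentan-1-one
Conditions: CF3CO2H, CH2Cl2, 0 to 22 °C; aq. NaHCO3
Reagents that add atoms: none
Why: Acid-mediated protodesilylation of an α-silyl alkene, known for 1-silylvinyl groups on β-keto quaternary carbons, removes the steering group and leaves the plain vinyl group, and a secondary β-hydroxy ketone and a 2-bromoalkene should tolerate cold trifluoroacetic acid for the time needed.

Step 5
Reactants: 12 (2S,3R)-2-[(1S)-3-bromo-1-hydroxybut-3-en-1-yl]-3-ethenyl-3-methylcyclopentan-1-one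
Product: 13 (1R,2S,3R)-2-[(1S)-3-bromo-1-hydroxybut-3-en-1-yl]-3-ethenyl-3-methyl-1-(propan-2-yl)cyclopentan-1-ol
Conditions: i-PrMgCl (excess), anhydrous CeCl3, THF, −78 to 0 °C; aq. NH4Cl
Reagents that add atoms: isopropylmagnesium chloride, CC(C)[Mg]Cl
Why: Organocerium 1,2-addition suppresses enolisation and reduction of the hindered β-hydroxy ketone, and the isopropyl group should enter C4 on the face anti to the adjacent C5 arm (the face also free of the pseudoaxial C1 methyl), which gives the 4R tertiary alcohol with hydroxyl cis to C6.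

Step 6
Reactants: 13 (1R,2S,3R)-2-[(1S)-3-bromo-1-hydroxybut-3-en-1-yl]-3-ethenyl-3-methyl-1-(propan-2-yl)cyclopentan-1-ol; 14 4-(acetyloxy)benzoyl chloride
Product: 15 (1S)-3-bromo-1-[(1S,2R,5R)-2-ethenyl-5-hydroxy-2-methyl-5-(propan-2-yl)cyclopentyl]but-3-en-1-yl 4-(acetyloxy)benzoate
Conditions: Et3N, DMAP (cat.), CH2Cl2, 0 to 22 °C
Reagents that add atoms: none
Why: DMAP-catalysed acylation by the acid chloride discriminates the secondary C6 hydroxyl from the tertiary C4 hydroxyl, and the phenol is carried as its acetate so that it cannot compete or oligomerise.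

Step 7
Reactants: 15 (1S)-3-bromo-1-[(1S,2R,5R)-2-ethenyl-5-hydroxy-2-methyl-5-(propan-2-yl)cyclopentyl]but-3-en-1-yl 4-(acetyloxy)benzoate
Product: 16 (1S)-3-bromo-1-[(1S,2R,5R)-2-hydroxy-5-methyl-5-(2-oxoethyl)-2-(propan-2-yl)cyclopentyl]but-3-en-1-yl 4-(acetyloxy)benzoate
Conditions: PdCl2(PhCN)2 (10 mol %), CuCl2·2H2O (10 mol %), AgNO2 (5 mol %), O2 (1 atm), t-BuOH/MeNO2, 22 °C
Reagents that add atoms: oxygen, O=O
Why: The nitrite-modified, aldehyde-selective Wacker oxidation is known to turn vinyl groups on quaternary carbons into the homologous aldehydes, the electron-poor 2-bromoalkene should be left alone, and no basic or reducing reagent touches the two esters.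

Step 8
Reactants: 16 (1S)-3-bromo-1-[(1S,2R,5R)-2-hydroxy-5-methyl-5-(2-oxoethyl)-2-(propan-2-yl)cyclopentyl]but-3-en-1-yl 4-(acetyloxy)benzoate
Product: 18 (3R,3aS,4S,7S,8aR)-3,7-dihydroxy-8a-methyl-6-methylidene-3-(propan-2-yl)decahydroazulen-4-yl 4-(acetyloxy)benzoate, via alkenylchromium species 17 (not isolated)
Conditions: CrCl2 (8 equiv), NiCl2 (5 mol %), degassed DMSO, high dilution (0.005 M), 22 to 40 °C; aq. potassium sodium tartrate work-up
Reagents that add atoms: none
Why: NiCl2 is reduced by CrCl2 to zerovalent nickel, which inserts into the C8–Br bond, and transmetalation to trivalent chromium gives alkenylchromium 17, a weakly basic carbon nucleophile that adds to the chromium-coordinated C9 aldehyde and leaves the benzoate, the aryl acetate and the free tertiary hydroxyl untouched. The closest known reaction type is the intramolecular Nozaki–Hiyama–Kishi alkenyl halide–aldehyde coupling used to close medium carbocycles as 2-methylidenecycloalkan-1-ols. The seven-membered ring closes by C8–C9 bond formation, a 7-exo-trig attack of the C8 alkenyl carbon on the aldehyde tethered through C7, C6, C5, C1 and C10. The new C9 stereocenter is controlled by the trans-disposed arms on C5 and C1 and by the C1 methyl: in the twist-chair transition state with the sp2 carbon C8 on the pseudo-twofold axis, the chromium-bound oxygen should avoid the pseudoaxial β position, which is syn-axial to the C1 methyl across C10, and take the pseudoequatorial α position, which gives 9S. The step needs cyclisation to outrun intermolecular coupling and protonolysis of the alkenyl metal, which high dilution, the short tether held on adjacent trans ring positions and the absence of any leaving group β to chromium should secure.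

Step 9
Reactants: 18 (3R,3aS,4S,7S,8aR)-3,7-dihydroxy-8a-methyl-6-methylidene-3-(propan-2-yl)decahydroazulen-4-yl 4-(acetyloxy)benzoate
Product: 19 ferugin, (3R,3aS,4S,7S,8aR)-3,7-dihydroxy-8a-methyl-6-methylidene-3-(propan-2-yl)decahydroazulen-4-yl 4-hydroxybenzoate
Conditions: pyrrolidine, CH2Cl2, 0 to 22 °C
Reagents that add atoms: none
Why: Aminolysis of the aryl acetate by pyrrolidine is much faster than attack on the hindered secondary benzoate, so the phenol should be released without loss or migration of the C6 acyl group.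

**Compound list**
1 | 3-methylcyclopent-2-en-1-one | CC1=CC(=O)CC1 | starting material
2 | ethynyl(trimethyl)silane | C#C[Si](C)(C)C | starting material
3 | bis(2-methylpropyl)[1-(trimethylsilyl)ethenyl]alumane (alkenylalane, formed in the flask) | C=C([Si](C)(C)C)[Al](CC(C)C)CC(C)C | intermediate
4 | ({(3S)-3-methyl-3-[1-(trimethylsilyl)ethenyl]cyclopent-1-en-1-yl}oxy)bis(2-methylpropyl)alumane (aluminium enolate, formed in the flask) | CC(C)C[Al](CC(C)C)OC1=C[C@](C)(CC1)C(=C)[Si](C)(C)C | intermediate
5 | trimethyl({(3S)-3-methyl-3-[1-(trimethylsilyl)ethenyl]cyclopent-1-en-1-yl}oxy)silane | C[Si](C)(C)OC1=C[C@](C)(CC1)C(=C)[Si](C)(C)C | intermediate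
6 | 3-bromobut-3-en-1-ol | OCCC(Br)=C | starting material
7 | 3-bromobut-3-enal | O=CCC(Br)=C | intermediate
8 | lithium (3S)-3-methyl-3-[1-(trimethylsilyl)ethenyl]cyclopent-1-en-1-olate (formed in the flask) | [Li]OC1=C[C@](C)(CC1)C(=C)[Si](C)(C)C | intermediate
9 | dibutyl({(3S)-3-methyl-3-[1-(trimethylsilyl)ethenyl]cyclopent-1-en-1-yl}oxy)borane (boron enolate, formed in the flask) | CCCCB(CCCC)OC1=C[C@](C)(CC1)C(=C)[Si](C)(C)C | intermediate
10 | (1S)-3-bromo-1-{(1S,2S)-2-methyl-5-oxo-2-[1-(trimethylsilyl)ethenyl]cyclopentyl}but-3-en-1-yl dibutylborinate (boron aldolate, formed in the flask) | C=C(Br)C[C@H](OB(CCCC)CCCC)[C@@H]1[C@](C)(CCC1=O)C(=C)[Si](C)(C)C | intermediate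
11 | (2S,3S)-2-[(1S)-3-bromo-1-hydroxybut-3-en-1-yl]-3-methyl-3-[1-(trimethylsilyl)ethenyl]cyclopentan-1-one | C=C(Br)C[C@H](O)[C@@H]1[C@](C)(CCC1=O)C(=C)[Si](C)(C)C | intermediate
12 | (2S,3R)-2-[(1S)-3-bromo-1-hydroxybut-3-en-1-yl]-3-ethenyl-3-methylcyclopentan-1-one | C=C(Br)C[C@H](O)[C@@H]1[C@](C)(CCC1=O)C=C | intermediate
13 | (1R,2S,3R)-2-[(1S)-3-bromo-1-hydroxybut-3-en-1-yl]-3-ethenyl-3-methyl-1-(propan-2-yl)cyclopentan-1-ol | C=C(Br)C[C@H](O)[C@@H]1[C@](C)(CC[C@@]1(O)C(C)C)C=C | intermediate
14 | 4-(acetyloxy)benzoyl chloride | CC(=O)Oc1ccc(cc1)C(Cl)=O | starting material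
15 | (1S)-3-bromo-1-[(1S,2R,5R)-2-ethenyl-5-hydroxy-2-methyl-5-(propan-2-yl)cyclopentyl]but-3-en-1-yl 4-(acetyloxy)benzoate | C=C(Br)C[C@H](OC(=O)c1ccc(OC(C)=O)cc1)[C@@H]1[C@](C)(CC[C@@]1(O)C(C)C)C=C | intermediate
16 | (1S)-3-bromo-1-[(1S,2R,5R)-2-hydroxy-5-methyl-5-(2-oxoethyl)-2-(propan-2-yl)cyclopentyl]but-3-en-1-yl 4-(acetyloxy)benzoate | C=C(Br)C[C@H](OC(=O)c1ccc(OC(C)=O)cc1)[C@@H]1[C@](C)(CC[C@@]1(O)C(C)C)CC=O | intermediate
17 | (1S)-3-(dichlorochromio)-1-[(1S,2R,5R)-2-hydroxy-5-methyl-5-(2-oxoethyl)-2-(propan-2-yl)cyclopentyl]but-3-en-1-yl 4-(acetyloxy)benzoate (alkenylchromium species, formed in the flask) | C=C([Cr](Cl)Cl)C[C@H](OC(=O)c1ccc(OC(C)=O)cc1)[C@@H]1[C@](C)(CC[C@@]1(O)C(C)C)CC=O | intermediate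
18 | (3R,3aS,4S,7S,8aR)-3,7-dihydroxy-8a-methyl-6-methylidene-3-(propan-2-yl)decahydroazulen-4-yl 4-(acetyloxy)benzoate | C=C1C[C@H](OC(=O)c2ccc(OC(C)=O)cc2)[C@@H]2[C@](C)(CC[C@@]2(O)C(C)C)C[C@@H]1O | intermediate
19 | ferugin, (3R,3aS,4S,7S,8aR)-3,7-dihydroxy-8a-methyl-6-methylidene-3-(propan-2-yl)decahydroazulen-4-yl 4-hydroxybenzoate | C=C1C[C@H](OC(=O)c2ccc(O)cc2)[C@@H]2[C@](C)(CC[C@@]2(O)C(C)C)C[C@@H]1O | target

**Step count**
Total steps: 9. Longest linear sequence: 8 steps (steps 1 and 3 to 9, from 3-methylcyclopent-2-en-1-one); step 2 is a one-step side branch.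

**Steps most likely to fail**

Step 3 (aldol). The β,γ-unsaturated aldehyde 7 may isomerise or self-condense before it is captured, and the hindered enolate may react slowly or with eroded anti selectivity. The fallback sets out from 5 and returns at 13; it sets C6 by chelate-controlled addition instead of by the aldol, and no sensitive aldehyde is handled. Lanthanide-triflate-catalysed Mukaiyama hydroxymethylation of 5 with aqueous formaldehyde (Yb(OTf)3, THF/H2O) should give (2S,3S)-2-(hydroxymethyl)-3-methyl-3-[1-(trimethylsilyl)ethenyl]cyclopentan-1-one F1, again by attack anti to the silylvinyl group. CF3CO2H then removes silicon to give (2S,3R)-3-ethenyl-2-(hydroxymethyl)-3-methylcyclopentan-1-one F2. Addition of i-PrMgCl/CeCl3 anti to the C5 arm gives (1R,2S,3R)-3-ethenyl-2-(hydroxymethyl)-3-methyl-1-(propan-2-yl)cyclopentan-1-ol F3. Dess–Martin oxidation of the primary alcohol gives (1R,2R,5R)-2-ethenyl-5-hydroxy-2-methyl-5-(propan-2-yl)cyclopentane-1-carbaldehyde F4. Indium-mediated 2-bromoallylation with 2,3-dibromopropene (C=C(Br)CBr) in THF/H2O should then give 13, through the chelate between the C4 hydroxyl and the aldehyde oxygen and attack on the carbonyl face turned away from C1.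

Step 8 (ring closure). Facial selectivity at C9 may be poor or may favour the epimer. The fallback sets out from 16 and returns at 18; the ring is still closed with CrCl2/NiCl2, but C9 is then set by reagent control. If the closure gives mainly the 9-epimer (3R,3aS,4S,7R,8aR)-3,7-dihydroxy-8a-methyl-6-methylidene-3-(propan-2-yl)decahydroazulen-4-yl 4-(acetyloxy)benzoate F5, Dess–Martin oxidation of the allylic alcohol (either epimer) gives the cross-conjugated enone (3R,3aS,4S,8aR)-3-hydroxy-8a-methyl-6-methylidene-7-oxo-3-(propan-2-yl)decahydroazulen-4-yl 4-(acetyloxy)benzoate F6. Corey–Bakshi–Shibata reduction with the (R)-methyl oxazaborolidine and catecholborane at −78 °C, the alkenyl arm acting as the large group, should then return 18.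

Step 4 (protodesilylation). The acid may dehydrate the β-hydroxy ketone or trigger cationic rearrangement next to the quaternary carbon. The fallback sets out from 11 and returns at 12. Neutral ipso-iododesilylation with N-iodosuccinimide in MeCN at 0 °C should give (2S,3S)-2-[(1S)-3-bromo-1-hydroxybut-3-en-1-yl]-3-(1-iodoethenyl)-3-methylcyclopentan-1-one F7. Chemoselective hydrodeiodination with Bu3SnH and catalytic Pd(PPh3)4, where insertion into C–I is far faster than into C–Br, then gives 12.

**Further compounds**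
F1 | step 3 | (2S,3S)-2-(hydroxymethyl)-3-methyl-3-[1-(trimethylsilyl)ethenyl]cyclopentan-1-one | OC[C@@H]1[C@](C)(CCC1=O)C(=C)[Si](C)(C)C
F2 | step 3 | (2S,3R)-3-ethenyl-2-(hydroxymethyl)-3-methylcyclopentan-1-one | OC[C@@H]1[C@](C)(CCC1=O)C=C
F3 | step 3 | (1R,2S,3R)-3-ethenyl-2-(hydroxymethyl)-3-methyl-1-(propan-2-yl)cyclopentan-1-ol | OC[C@@H]1[C@](C)(CC[C@@]1(O)C(C)C)C=C
F4 | step 3 | (1R,2R,5R)-2-ethenyl-5-hydroxy-2-methyl-5-(propan-2-yl)cyclopentane-1-carbaldehyde | O=C[C@@H]1[C@](C)(CC[C@@]1(O)C(C)C)C=C
F5 | step 8 | (3R,3aS,4S,7R,8aR)-3,7-dihydroxy-8a-methyl-6-methylidene-3-(propan-2-yl)decahydroazulen-4-yl 4-(acetyloxy)benzoate | C=C1C[C@H](OC(=O)c2ccc(OC(C)=O)cc2)[C@@H]2[C@](C)(CC[C@@]2(O)C(C)C)C[C@H]1O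
F6 | step 8 | (3R,3aS,4S,8aR)-3-hydroxy-8a-methyl-6-methylidene-7-oxo-3-(propan-2-yl)decahydroazulen-4-yl 4-(acetyloxy)benzoate | C=C1C[C@H](OC(=O)c2ccc(OC(C)=O)cc2)[C@@H]2[C@](C)(CC[C@@]2(O)C(C)C)CC1=O
F7 | step 4 | (2S,3S)-2-[(1S)-3-bromo-1-hydroxybut-3-en-1-yl]-3-(1-iodoethenyl)-3-methylcyclopentan-1-one | C=C(Br)C[C@H](O)[C@@H]1[C@](C)(CCC1=O)C(I)=C
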